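**The flask.** The constants set two users against each other for dissolved substrate: the side step, which spends it in pairs, and partner, which spends it singly.

    solid substrate ⇌ dissolved substrate, rate k1*(cs1 - [dissolved substrate]) while solid is left; crystals form when [dissolved substrate] > cs1 (cs1 = 14 mM, k1 = 0.016 /h)
    dissolved substrate + partner → target (k2 = 4.1 /M/h)
    2 dissolved substrate → side product (k3 = 5.2 /M/h)
    solid reagent ⇌ partner, rate k4*(cs4 - [partner]) while solid is left; crystals form when [partner] > cs4 (cs4 = 7.4 mM, k4 = 0.015 /h)

solid substrate 23 mM; solid reagent 1.20 equiv; time 10 d

- a species is counted by the solid substrate in it: one side product counts as two
- for a step with 2 of a species take k times the square, and two of it per event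
- given per volume of solution although it is solid: solid substrate, solid reagent
- at the start none of the solid substrate is in solution
- at the start none of the solid reagent is in solution
- run time (flask): 10 d

- how much target there is at 10 d, in percent of the solid substrate charged
- the change that raises the amount of target at 10 d, in percent of the solid substrate charged most ("none" if none brings more than 2 percentage points) (Thursday's / Monday's / Wednesday's / Friday's / none)
- amount of target at 10 d, in percent of the solid substrate charged, after Wednesday's

- Thursday's: doubling the solubility in step 1, all else as stated
- Monday's: doubling the dissolution coefficient of step 1, all else as stated
- Wednesday's: doubling the solubility in step 4, all else as stated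
- Friday's: doubling the dissolution coefficient of step 4, all else as stated

**First pass.** While solid lasts, dissolved substrate levels off where dissolution equals loss. We take the side step as the large loss and balance it alone, which puts dissolved substrate at 17.1% of the charge. Partner levels off where its dissolution equals its use, at 15.5%. Adding the loss to target as the correction brings dissolved substrate down to 14.8%.

**The share.** Partner's claim is its rate constant times partner; the side claim, larger, is twice its constant times dissolved substrate. So we reckon that 29.3% goes to target: the fraction of consumed dissolved substrate that becomes target, our target share, or selectivity. The solid lasts about 5.65 d, shorter than the run, so we expect about that share as yield.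

**Thursday's change.** The first pass gives dissolved substrate 25.4% and partner 12.4%, so the share falls to 17.3%.

**Monday's change.** Dissolved substrate reaches 22.6% and partner 13.3%, so the share falls to 20.2%.

**Wednesday's change.** Partner goes to 31.0%, and the share rises to 48.8%.

**Friday's change.** Partner goes to 20.9%, and the share rises to 37.0%. So Wednesday's share is the highest we reckon, and we pick that change.

**The forecast.** It gives 33% of target, picks Wednesday's, and gives 52% after that change, holding that “Partner supply is the lever against the side reaction”. It picks the change we pick, and both our figures lie lower.

**What comes.** The flask gives 30.1% of target, and the best change is Wednesday's, a gain of 19 percentage points. Side product holds 69.2% of the charge in this flask at 10.0 d. The target share of that moment, worked from this flask's own readings at 5.00 d, is 30.2%. Wednesday's flask, reckoned at a share of 48.8%, gives 48.8%.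

The numbers are invented, and the outcome is calculated.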